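**Retrosynthetic overview**

1. The target is the meso (6S,6′R) isomer. Its two C6 centres are set last, one ring after the other, by two pseudo-enantiomeric amine-catalysed 1,3-proton shifts on achiral β,β-carotene-3,3′-dione.
2. Both rings of that dione close in one operation: a two-fold Michael/aldol annulation of an acyclic C28 polyene bis(methyl ketone) with two mesityl oxide units (bonds C6–C1 and C4=C5 at each end), quenched from the dienolate as the deconjugated dione.
3. C28 diketone ⇐ crocetindialdehyde (C20) + two C4 ketal ylides (Wittig, C7=C8).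
4. Crocetindialdehyde ⇐ C10 dialdehyde + 2 × C2 + 2 × C3 Wittig units.
5. Ring order: no ring exists until step 5; there both end rings form together.

Assumption: the SMILES encodes 6S at one ring and 6R at the other, i.e. the achiral meso diastereomer, so "single enantiomer" is read as this single stereoisomer free of the (6R,6′R)/(6S,6′S) pair. Which of the two pseudo-enantiomeric catalysts gives which sense is not known in advance and does not matter: used in sequence they give the meso compound either way (18 is drawn 6′S).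

**Step 1**
Reactants: 1 (2E,4E,6E)-2,7-dimethylocta-2,4,6-trienedial; 2 (1,3-dioxolan-2-ylmethyl)triphenylphosphonium bromide
Product: 5 (2E,4E,6E,8E,10E)-4,9-dimethyldodeca-2,4,6,8,10-pentaenedial, via dioxolanylmethylidene ylide 3 (not isolated), via C14 bis(dioxolane) 4 (not isolated)
Conditions: 2 (2.5 equiv), KOtBu (2.5 equiv), THF, 0 °C to rt; then 1 M aq HCl, THF, rt
Reagents that add atoms: water, O
Why: Two-fold Wittig olefination followed by acetal hydrolysis adds a two-carbon enal unit at each end, and the acid equilibrates the new enal double bonds to E; no stereocentre is formed.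

**Step 2**
Reactants: 5 (2E,4E,6E,8E,10E)-4,9-dimethyldodeca-2,4,6,8,10-pentaenedial; 6 2-(triphenyl-λ5-phosphanylidene)propanal
Product: 7 (2E,4E,6E,8E,10E,12E,14E)-2,6,11,15-tetramethylhexadeca-2,4,6,8,10,12,14-heptaenedial (crocetindialdehyde)
Conditions: 6 (2.4 equiv), toluene, 80 °C, Ar, dark
Reagents that add atoms: none
Why: Wittig olefination with a stabilized ylide is E-selective, and the α-methyl enal product is less electrophilic than 5, so one C3 unit is added per end; no stereocentre is formed.

**Step 3**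
Reactants: 8 2-(2-bromoethyl)-2-methyl-1,3-dioxolane; 9 triphenylphosphine
Product: 10 [2-(2-methyl-1,3-dioxolan-2-yl)ethyl]triphenylphosphonium bromide
Conditions: toluene, 100 °C, 48 h
Reagents that add atoms: none
Why: SN2 quaternisation of triphenylphosphine by a primary bromide gives the Wittig salt; the ketal is inert to these conditions.

**Step 4**
Reactants: 7 crocetindialdehyde; 10 [2-(2-methyl-1,3-dioxolan-2-yl)ethyl]triphenylphosphonium bromide
Product: 13 (4E,6E,8E,10E,12E,14E,16E,18E,20E)-6,10,15,19-tetramethyltetracosa-4,6,8,10,12,14,16,18,20-nonaene-2,23-dione, via ketal ylide 11 (not isolated), via C28 bis(dioxolane) 12 (not isolated)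
Conditions: 10 (2.6 equiv), NaN(SiMe3)2 (2.6 equiv), THF, −78 °C to rt; I2 (2 mol%), CH2Cl2, daylight, rt; then 1 M aq HCl, THF, 0 °C to rt; Ar throughout
Reagents that add atoms: water, O
Why: Wittig olefination with the non-stabilized ylide builds C7=C8 at both ends, iodine-catalysed photoequilibration turns the sterically hindered Z bonds into E, and dilute acid unmasks the two methyl ketones without moving the β,γ double bond out of the polyene; no stereocentre is formed.

**Step 5**
Reactants: 13 (all-E)-6,10,15,19-tetramethyltetracosa-4,6,8,10,12,14,16,18,20-nonaene-2,23-dione; 14 4-methylpent-3-en-2-one (mesityl oxide)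
Product: 17 β,β-carotene-3,3′-dione, via bis(1,5-diketone) 15 (not isolated), via dipotassium bis(dienolate) 16 (not isolated)
Conditions: 14 (10 equiv), KOtBu (5 equiv), THF–t-BuOH 5:1, 0 to 45 °C, Ar, dark; then dilute with THF, −78 °C, AcOH (12 equiv)
Reagents that add atoms: none
Why: Two-fold Robinson-type annulation (Michael addition then intramolecular aldol condensation, the bond set known for acetoacetic ester plus mesityl oxide giving a 4-substituted isophorone): C6–H of 13 is α to the ketone and allylic to the nonaene, hence far more acidic than any proton of mesityl oxide, so only the polyenolate adds; attack through remote chain positions is reversible and cannot cyclize, whereas the C6 adduct 15 closes to the six-membered enone; excess base stores each new ring as the extended dienolate 16, and kinetic protonation at C4 releases the deconjugated β,γ-enone rings of 17, which carry no stereocentre.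

**Step 6**
Reactants: 17 β,β-carotene-3,3′-dione
Product: 18 (6′S)-β,ε-carotene-3,3′-dione
Conditions: 9-amino(9-deoxy)epi-quinine (10 mol%), CF3CO2H (20 mol%), toluene, 0 °C, Ar, dark; stopped at about half conversion of the ring ends; chromatography on deactivated silica (recovered 17 recycled)
Reagents that add atoms: none
Why: Amine-catalysed enantioselective isomerization of a β,γ- to an α,β-unsaturated cyclohexenone (iminium, then dienamine, then γ-protonation by the protonated quinuclidine) creates C6′ under catalyst control; the two ends react independently, so stopping at half conversion gives mainly the mono-isomerized dione, which differs in chromophore from 17 and from doubly isomerized material.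

**Step 7**
Reactants: 18 (6′S)-β,ε-carotene-3,3′-dione
Product: 19 (6S,6′R)-ε,ε-carotene-3,3′-dione (meso)
Conditions: 9-amino(9-deoxy)epi-quinidine (10 mol%), CF3CO2H (20 mol%), toluene, 0 °C to rt, Ar, dark; crystallization
Reagents that add atoms: none
Why: The same dienamine γ-protonation with the pseudo-enantiomeric catalyst sets the second centre with the opposite sense, which makes the product meso whichever absolute sense each catalyst has; the first centre lies in a hindered conjugated enone that re-forms an iminium only slowly and is therefore kept.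

**Compound list**

1 | (2E,4E,6E)-2,7-dimethylocta-2,4,6-trienedial (C10 dialdehyde) | O=C/C(C)=C/C=C/C=C(C)/C=O | starting material
2 | (1,3-dioxolan-2-ylmethyl)triphenylphosphonium bromide | [Br-].C1COC(O1)C[P+](c1ccccc1)(c1ccccc1)c1ccccc1 | starting material
3 | (1,3-dioxolan-2-ylmethylidene)triphenyl-λ5-phosphane | C1COC(O1)C=P(c1ccccc1)(c1ccccc1)c1ccccc1 | intermediate
4 | 2,2′-[(3E,5E,7E)-3,8-dimethyldeca-1,3,5,7,9-pentaene-1,10-diyl]bis(1,3-dioxolane), E/Z mixture at the two new double bonds | C1COC(O1)C=C/C(C)=C/C=C/C=C(C)/C=CC1OCCO1 | intermediate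
5 | (2E,4E,6E,8E,10E)-4,9-dimethyldodeca-2,4,6,8,10-pentaenedial (C14 dialdehyde) | O=C/C=C/C(C)=C/C=C/C=C(C)/C=C/C=O | intermediate
6 | 2-(triphenyl-λ5-phosphanylidene)propanal | CC(C=O)=P(c1ccccc1)(c1ccccc1)c1ccccc1 | starting material
7 | (2E,4E,6E,8E,10E,12E,14E)-2,6,11,15-tetramethylhexadeca-2,4,6,8,10,12,14-heptaenedial (crocetindialdehyde) | O=C/C(C)=C/C=C/C(C)=C/C=C/C=C(C)/C=C/C=C(C)/C=O | intermediate
8 | 2-(2-bromoethyl)-2-methyl-1,3-dioxolane | CC1(CCBr)OCCO1 | starting material
9 | triphenylphosphine | c1ccc(cc1)P(c1ccccc1)c1ccccc1 | starting material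
10 | [2-(2-methyl-1,3-dioxolan-2-yl)ethyl]triphenylphosphonium bromide | [Br-].CC1(CC[P+](c2ccccc2)(c2ccccc2)c2ccccc2)OCCO1 | intermediate
11 | [2-(2-methyl-1,3-dioxolan-2-yl)ethylidene]triphenyl-λ5-phosphane | CC1(CC=P(c2ccccc2)(c2ccccc2)c2ccccc2)OCCO1 | intermediate
12 | 2,2′-[(2E,4E,6E,8E,10E,12E,14E,16E,18E)-4,8,13,17-tetramethylicosa-2,4,6,8,10,12,14,16,18-nonaene-1,20-diyl]bis(2-methyl-1,3-dioxolane) | CC1(OCCO1)C/C=C/C(C)=C/C=C/C(C)=C/C=C/C=C(C)/C=C/C=C(C)/C=C/CC1(C)OCCO1 | intermediate
13 | (4E,6E,8E,10E,12E,14E,16E,18E,20E)-6,10,15,19-tetramethyltetracosa-4,6,8,10,12,14,16,18,20-nonaene-2,23-dione | CC(=O)C/C=C/C(C)=C/C=C/C(C)=C/C=C/C=C(C)/C=C/C=C(C)/C=C/CC(C)=O | intermediate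
14 | 4-methylpent-3-en-2-one (mesityl oxide) | CC(C)=CC(C)=O | starting material
15 | (all-E)-5,24-diacetyl-4,4,8,12,17,21,25,25-octamethyloctacosa-6,8,10,12,14,16,18,20,22-nonaene-2,27-dione, mixture of diastereomers | CC(=O)CC(C)(C)C(C(C)=O)/C=C/C(C)=C/C=C/C(C)=C/C=C/C=C(C)/C=C/C=C(C)/C=C/C(C(C)=O)C(C)(C)CC(C)=O | intermediate
16 | dipotassium 4,4′-[(all-E)-3,7,12,16-tetramethyloctadeca-1,3,5,7,9,11,13,15,17-nonaene-1,18-diyl]bis(3,5,5-trimethylcyclohexa-1,3-dien-1-olate) | [K+].[K+].[O-]C1=CC(C)=C(/C=C/C(C)=C/C=C/C(C)=C/C=C/C=C(C)/C=C/C=C(C)/C=C/C2=C(C)C=C([O-])CC2(C)C)C(C)(C)C1 | intermediate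
17 | β,β-carotene-3,3′-dione; 4,4′-[(all-E)-3,7,12,16-tetramethyloctadeca-1,3,5,7,9,11,13,15,17-nonaene-1,18-diyl]bis(3,5,5-trimethylcyclohex-3-en-1-one) | CC1=C(/C=C/C(C)=C/C=C/C(C)=C/C=C/C=C(C)/C=C/C=C(C)/C=C/C2=C(C)CC(=O)CC2(C)C)C(C)(C)CC(=O)C1 | intermediate
18 | (6′S)-β,ε-carotene-3,3′-dione | CC1=CC(=O)CC(C)(C)[C@@H]1/C=C/C(C)=C/C=C/C(C)=C/C=C/C=C(C)/C=C/C=C(C)/C=C/C1=C(C)CC(=O)CC1(C)C | intermediate
19 | (6S,6′R)-ε,ε-carotene-3,3′-dione (meso) | CC1=CC(=O)CC(C)(C)[C@@H]1/C=C/C(C)=C/C=C/C(C)=C/C=C/C=C(C)/C=C/C=C(C)/C=C/[C@H]1C(C)=CC(=O)CC1(C)C | target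

**Step count**

Total steps: 7. Longest linear sequence: 6 steps (1 → 5 → 7 → 13 → 17 → 18 → 19); step 3 supplies reagent 10.

**Steps most likely to fail, with fallbacks**

Most at risk is step 5. Mesityl oxide is a hindered, sluggish Michael acceptor, the polyenolate of 13 is ambident, and the aldol closure could in principle use the other methyl ketone. The fallback sets out from 13 and comes back at 17. Allyl acetoacetate and acetone are condensed with TiCl4 and pyridine to the doubly activated acceptor prop-2-en-1-yl 2-acetyl-3-methylbut-2-enoate F1. The bis(enolate) of 13 (KOtBu, THF) adds to F1, and a Hagemann-type aldol condensation of the acetoacetate methyl onto the C5 ketone closes both rings to the bis(allyl β-keto ester) F2. Pd(PPh3)4 (zerovalent palladium) with HCO2H and Et3N in THF at rt removes both ester groups by deallylation and decarboxylation, giving ε,ε-carotene-3,3′-dione as the mixture of its three stereoisomers F3. KOtBu in THF followed by AcOH at −78 °C deconjugates F3 to 17.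

Second is step 6. The substrate has a tetrasubstituted β,γ double bond and a neopentyl γ-carbon, protonation could stray further along the polyene, and the yield is statistically capped near half. The fallback sets out from 17 and comes back at 19. A catalytic achiral base (DBU, toluene, rt) conjugates both rings without selectivity and gives 19 together with (6R,6′R)-ε,ε-carotene-3,3′-dione F4 and (6S,6′S)-ε,ε-carotene-3,3′-dione F5 in about 2:1:1. Preparative HPLC on amylose tris(3,5-dimethylphenylcarbamate) isolates 19. F4 and F5 are returned to 17 by KOtBu then AcOH at −78 °C.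

Third is step 4. The non-stabilized ylide is strongly basic toward a base-sensitive polyene dialdehyde and gives mainly Z olefins that must be isomerized. The fallback sets out from 7 and 8 and comes back at 12. Bromide 8 and 1-phenyl-1H-tetrazole-5-thiol (K2CO3, acetone) give 5-{[2-(2-methyl-1,3-dioxolan-2-yl)ethyl]sulfanyl}-1-phenyl-1H-tetrazole F6. Oxidation with H2O2 and catalytic (NH4)6Mo7O24 in ethanol gives 5-{[2-(2-methyl-1,3-dioxolan-2-yl)ethyl]sulfonyl}-1-phenyl-1H-tetrazole F7. Julia–Kocienski olefination of 7 with F7 (KN(SiMe3)2, DME, −60 °C to rt) gives 12 directly with E geometry, and the acid hydrolysis of step 4 then leads to 13.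

**Further compounds**

F1 | step 5 | prop-2-en-1-yl 2-acetyl-3-methylbut-2-enoate | CC(=O)C(=C(C)C)C(=O)OCC=C
F2 | step 5 | diprop-2-en-1-yl 3,3′-[(all-E)-3,7,12,16-tetramethyloctadeca-1,3,5,7,9,11,13,15,17-nonaene-1,18-diyl]bis(2,2,4-trimethyl-6-oxocyclohex-4-ene-1-carboxylate), stereoisomer mixture | C=CCOC(=O)C1C(=O)C=C(C)C(/C=C/C(C)=C/C=C/C(C)=C/C=C/C=C(C)/C=C/C=C(C)/C=C/C2C(C)=CC(=O)C(C(=O)OCC=C)C2(C)C)C1(C)C
F3 | step 5 | ε,ε-carotene-3,3′-dione, mixture of the three stereoisomers | CC1=CC(=O)CC(C)(C)C1/C=C/C(C)=C/C=C/C(C)=C/C=C/C=C(C)/C=C/C=C(C)/C=C/C1C(C)=CC(=O)CC1(C)C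
F4 | step 6 | (6R,6′R)-ε,ε-carotene-3,3′-dione | CC1=CC(=O)CC(C)(C)[C@H]1/C=C/C(C)=C/C=C/C(C)=C/C=C/C=C(C)/C=C/C=C(C)/C=C/[C@H]1C(C)=CC(=O)CC1(C)C
F5 | step 6 | (6S,6′S)-ε,ε-carotene-3,3′-dione | CC1=CC(=O)CC(C)(C)[C@@H]1/C=C/C(C)=C/C=C/C(C)=C/C=C/C=C(C)/C=C/C=C(C)/C=C/[C@@H]1C(C)=CC(=O)CC1(C)C
F6 | step 4 | 5-{[2-(2-methyl-1,3-dioxolan-2-yl)ethyl]sulfanyl}-1-phenyl-1H-tetrazole | CC1(CCSc2nnnn2-c2ccccc2)OCCO1
F7 | step 4 | 5-{[2-(2-methyl-1,3-dioxolan-2-yl)ethyl]sulfonyl}-1-phenyl-1H-tetrazole | CC1(CCS(=O)(=O)c2nnnn2-c2ccccc2)OCCO1
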